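**Plan**

1. Retrosynthesis (eremophilane numbering; ring A = C1–C5 + C10, ring B = C5–C10; α = the face opposite the C5 methyl): the C3 ester is cut at its Z-alkene and at the acyl–O bond; the C9 carbinol, C8–OH and C7–isopropenyl go back to a ring-B enone; ring A is cut at C2–C3 and C1–C10; last, C4–C5 is cut.
2. What makes the ring-A event possible: C3 carries oxygen and C10 lies next to the oxygenated C9. C3 can therefore be an aldehyde carbon and C10 the α′ carbon of a C9 enone in ring B. The unit C3–C4–C5–C10 is bridged by a two-carbon reagent that is nucleophilic at C2 and electrophilic at C1, 1-(phenylsulfonyl)vinyllithium.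
3. Forward: ring B comes from 3-methylcyclohex-2-en-1-one, C4 and C5 from an Ireland–Claisen shift, ring A is closed in one flask, then C7, C8 and C9 are dressed and the side chain is joined by a Z-selective olefination.
4. Stereochemistry: a CBS reduction sets a carbinol that is relayed to C5 and C4; Felkin–Anh addition sets C3; base equilibration sets C10; the axial C5 methyl sends the cuprate (C7) and the oxidant (C8) to the α face; dissolving-metal reduction gives the equatorial C9 alcohol; C4′ is bought as methyl (R)-2-hydroxybutanoate.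

Key step: step 8

Remark: [bis(2,2,2-trifluoroethoxy)phosphoryl]acetic acid (26) is taken as a purchasable reagent.

**Route**

Step 1
Reactants: 1 3-methylcyclohex-2-en-1-one
Product: 2 (1R)-3-methylcyclohex-2-en-1-ol
Conditions: (S)-2-methyl-CBS-oxazaborolidine (10 mol%), catecholborane, toluene, −78 °C
Reagents that add atoms: none
Why: Corey–Bakshi–Shibata reduction of an enone, in which the alkenyl arm acts as the large group, so the (S)-catalyst should deliver the (R)-allylic alcohol.

Step 2
Reactants: 2 (1R)-3-methylcyclohex-2-en-1-ol; 3 propanoyl chloride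
Product: 4 (1R)-3-methylcyclohex-2-en-1-yl propanoate
Conditions: EtCOCl, pyridine, DMAP (cat.), CH2Cl2, 0 °C
Reagents that add atoms: propanoyl chloride, CCC(=O)Cl
Why: Base-mediated O-acylation, which keeps the ionisable allylic C–O bond and its configuration intact.

Step 3
Reactants: 4 (1R)-3-methylcyclohex-2-en-1-yl propanoate
Product: 7 methyl (2R)-2-[(1S)-1-methylcyclohex-2-en-1-yl]propanoate, via (Z)-silyl ketene acetal 5 (not isolated), via silyl ester 6 (not isolated)
Conditions: LiN(iPr)2, tBuMe2SiCl, THF/DMPU, −78 °C (in situ trapping), then 65 °C; then CsF, MeI, DMF, 23 °C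
Reagents that add atoms: iodomethane, CI
Why: Ireland–Claisen rearrangement, in which the C4–C5 bond forms on the face of the departing C–O bond (fixing C5) and the (Z)-ketene acetal reacting through the boat-like transition state preferred by cyclohex-2-enyl esters should place the C4 methyl as drawn; fluoride then cleaves the silyl ester and the carboxylate is methylated.

Step 4
Reactants: 7 methyl (2R)-2-[(1S)-1-methylcyclohex-2-en-1-yl]propanoate
Product: 8 methyl (2R)-2-[(1S)-3-hydroxy-1-methylcyclohexyl]propanoate (carbinol epimers)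
Conditions: 9-BBN, THF, 65 °C; then H2O2, NaOH (aq.), 0 °C
Reagents that add atoms: hydrogen peroxide, OO
Why: Hydroboration–oxidation with a bulky borane, which should place boron on the alkene carbon remote from the quaternary centre (C9); the carbinol configuration is irrelevant because it is oxidised next.

Step 5
Reactants: 8 methyl (2R)-2-[(1S)-3-hydroxy-1-methylcyclohexyl]propanoate
Product: 10 methyl (2R)-2-[(1S)-1-methyl-5-oxocyclohex-3-en-1-yl]propanoate, via saturated ketone 9 (not isolated)
Conditions: IBX (4 equiv), DMSO, 25 → 80 °C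
Reagents that add atoms: none
Why: IBX oxidation of the alcohol followed by IBX dehydrogenation of the ketone, which can only run toward C8–C7 because the other α-carbon (C10) is flanked by the quaternary C5.

Step 6
Reactants: 10 methyl (2R)-2-[(1S)-1-methyl-5-oxocyclohex-3-en-1-yl]propanoate
Product: 11 methyl (2R)-2-[(1S)-5-{[tert-butyl(dimethyl)silyl]oxy}-1-methylcyclohexa-3,5-dien-1-yl]propanoate
Conditions: LiN(iPr)2, tBuMe2SiCl, DMPU, THF, −78 °C (in situ trapping)
Reagents that add atoms: tert-butyl(chloro)dimethylsilane, CC(C)(C)[Si](C)(C)Cl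
Why: Kinetic α′-deprotonation of the enone with O-silylation gives the cross-conjugated silyl dienol ether, which masks the ketone and stores C10 as the latent nucleophile.

Step 7
Reactants: 11 silyl dienol ether ester
Product: 12 (2R)-2-[(1S)-5-{[tert-butyl(dimethyl)silyl]oxy}-1-methylcyclohexa-3,5-dien-1-yl]propanal
Conditions: iBu2AlH (1.1 equiv), CH2Cl2, −78 °C; Rochelle salt
Reagents that add atoms: none
Why: Half-reduction of the ester through its aluminium hemiacetal, which collapses only on work-up; the hindered C4 centre and the silyl dienol ether should survive the cold, non-basic conditions.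

Step 8
Reactants: 12 aldehyde with silyl dienol ether; 13 phenyl vinyl sulfone
Product: 17 (4aR,5R,6S,8aR)-6-hydroxy-4a,5-dimethyl-7-(phenylsulfonyl)-4a,5,6,7,8,8a-hexahydronaphthalen-1(4H)-one (trans-fused; both C7 epimers), via 1-(phenylsulfonyl)vinyllithium 14 (not isolated), via lithium alkoxide adduct 15 (not isolated), via ring-fusion epimer mixture 16 (not isolated)
Conditions: 13, MeLi, THF, −95 °C; add 12, −95 → −78 °C; then Bu4NF (anhydrous), −78 → 0 °C; then DBU, 23 °C
Reagents that add atoms: phenyl vinyl sulfone, C=CS(=O)(=O)c1ccccc1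
Why: The α-lithiated vinyl sulfone adds to the aldehyde carbon C3 (C2–C3 bond); fluoride then frees the cross-conjugated dienolate of ring B, whose C10 adds to the terminal carbon C1 of the tethered vinyl sulfone (C1–C10 bond), and the α-sulfonyl carbanion is protonated. The closest known reaction types are the addition of α-metalated vinyl sulfones to aldehydes (Morita–Baylis–Hillman-type adducts) and the intramolecular Michael addition of ketone enolates to vinyl sulfones, run here in one flask. Ring A closes in the 6-(enolexo)-endo-trig mode. C3 is set by Felkin–Anh addition anti to the quaternary C5 substituent of C4, which gives the 3α-O/4β-Me relationship; C10, α to the C9 ketone, is set by DBU equilibration to the trans-fused isomer that keeps 3-OH and 4-Me equatorial; the sulfone-bearing C2 is not controlled and is deleted in step 11. The step needs aldehyde over ketone selectivity (secured by the silyl dienol ether mask), C10 over C8 attack (only the α′ carbon is unmasked and only it reaches C1 through a six-membered closure) and ring closure over oligomerisation or a second Michael addition of the sulfonyl carbanion to C7 (low temperature, dilution and proton quench).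

Step 9
Reactants: 17 trans-fused hydroxy sulfone enone; 18 isopropenylmagnesium bromide
Product: 19 bis(trimethylsilyl) compound: 3α-OSiMe3 ether and Δ8 trimethylsilyl enol ether with 7α-isopropenyl
Conditions: CH2=C(CH3)MgBr (4 equiv), CuBr·SMe2 (20 mol%), Me3SiCl, DMPU, THF, −78 → −40 °C; Et3N
Reagents that add atoms: isopropenylmagnesium bromide, CC(=C)[Mg]Br; chlorotrimethylsilane, C[Si](C)(C)Cl
Why: Copper-catalysed conjugate addition with silyl trapping, in which the β face at C7 is blocked 1,3-diaxially by the C5 methyl so the isopropenyl group should enter α (equatorial), and the enolate is fixed regiospecifically as the Δ8 silyl enol ether while the C3 hydroxyl is silylated.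

Step 10
Reactants: 19 bis(trimethylsilyl) compound
Product: 22 3α,8α-dihydroxy-9-ketone (sulfone retained), via silyloxy epoxide 20 (not isolated), via bis-silylated ketol 21 (not isolated)
Conditions: dimethyldioxirane, acetone/CH2Cl2, −78 °C; then citric acid, MeOH, 0 °C
Reagents that add atoms: dimethyldioxirane, CC1(C)OO1
Why: Rubottom oxidation, in which the electron-rich silyl enol ether should react far faster than the isopropenyl group and from the α face (anti to the angular methyl, axial at C8), giving the 8α-hydroxy ketone after silyl transfer and methanolysis.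

Step 11
Reactants: 22 3α,8α-dihydroxy-9-ketone
Product: 24 (1S,2R,3S,4aR,5R,6R,8aR)-4a,5-dimethyl-3-(prop-1-en-2-yl)decahydronaphthalene-1,2,6-triol, via dilithium dialkoxide 23 (not isolated)
Conditions: LiN(SiMe3)2 (2 equiv), THF, −78 °C; then Li, NH3(l)/THF, EtOH, −78 → −33 °C; NH4Cl
Reagents that add atoms: none
Why: Dissolving-metal reduction gives the thermodynamically preferred equatorial 9α-alcohol (hydride reagents would attack anti to the C5 methyl and give 9β) and cleaves the C2–S bond in the same flask (reductive desulfonylation); the pre-formed alkoxides cannot leave as oxide, which should suppress both elimination at C2/C3 and loss of the C8 oxygen.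

Step 12
Reactants: 24 triol
Product: 25 8,9-acetonide of 24 with free C3 hydroxyl
Conditions: 2,2-dimethoxypropane, PPTS (cat.), acetone, 23 °C
Reagents that add atoms: 2,2-dimethoxypropane, COC(C)(C)OC
Why: Acid-catalysed ketalisation, in which only the cis-8,9-diol can form a cyclic ketal and the isolated C3 hydroxyl is left free.

Step 13
Reactants: 25 acetonide alcohol; 26 [bis(2,2,2-trifluoroethoxy)phosphoryl]acetic acid
Product: 27 C3 phosphonoacetate ester of 25
Conditions: 26, DCC, DMAP (cat.), CH2Cl2, 0 → 23 °C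
Reagents that add atoms: [bis(2,2,2-trifluoroethoxy)phosphoryl]acetic acid, OC(=O)CP(=O)(OCC(F)(F)F)OCC(F)(F)F
Why: Steglich esterification of the equatorial C3 alcohol with an acid that has no alkene to isomerise; no stereocentre is touched.

Step 14
Reactants: 28 methyl (2R)-2-hydroxybutanoate; 29 angelic acid [(2Z)-2-methylbut-2-enoic acid]
Product: 31 methyl (2R)-2-{[(2Z)-2-methylbut-2-enoyl]oxy}butanoate, via mixed anhydride 30 (not isolated)
Conditions: 29, 2,4,6-trichlorobenzoyl chloride, Et3N, toluene, 23 °C; then 28, 80 °C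
Reagents that add atoms: angelic acid, C/C=C(/C)C(=O)O
Why: Yamaguchi mixed-anhydride esterification run without DMAP, which avoids the conjugate-addition pathway that turns angelates into tiglates; the carbinol centre is not involved.

Step 15
Reactants: 31 methyl (2R)-2-{[(2Z)-2-methylbut-2-enoyl]oxy}butanoate
Product: 32 (2R)-1-oxobutan-2-yl (2Z)-2-methylbut-2-enoate
Conditions: iBu2AlH (1.0 equiv), CH2Cl2, −90 °C; used crude
Reagents that add atoms: none
Why: Ester half-reduction, in which the methyl ester activated by the α-acyloxy group should react before the hindered, conjugated angelate; low temperature and immediate use protect the α-acyloxy aldehyde centre.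

Step 16
Reactants: 27 phosphonoacetate ester; 32 (2R)-1-oxobutan-2-yl (2Z)-2-methylbut-2-enoate
Product: 34 8,9-acetonide of the target, via potassium phosphonate anion 33 (not isolated)
Conditions: KN(SiMe3)2, 18-crown-6, THF, −78 °C; then 32, −78 °C
Reagents that add atoms: (2R)-1-oxobutan-2-yl (2Z)-2-methylbut-2-enoate, CC[C@@H](OC(=O)/C(C)=C\C)C=O
Why: Still–Gennari olefination, in which the trifluoroethyl phosphonate with a dissociated potassium counter-ion should give the (Z)-enoate under kinetic control; the acylated γ-oxygen cannot lactonise.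

Step 17
Reactants: 34 8,9-acetonide of the target
Product: 35 target, (1R,2R,4aR,5S,6R,7S,8aR)-5,6-dihydroxy-1,8a-dimethyl-7-(prop-1-en-2-yl)decahydronaphthalen-2-yl (2Z,4R)-4-{[(2Z)-2-methylbut-2-enoyl]oxy}hex-2-enoate
Conditions: AcOH/H2O (4:1), 40 °C
Reagents that add atoms: none
Why: Mild acid hydrolysis of the acetonide, which the esters, the (Z)-enoate, the angelate and the isopropenyl group should tolerate.

**Compound list**

1 | 3-methylcyclohex-2-en-1-one | CC1=CC(=O)CCC1 | starting material
2 | (1R)-3-methylcyclohex-2-en-1-ol | CC1=C[C@H](O)CCC1 | intermediate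
3 | propanoyl chloride | CCC(=O)Cl | starting material
4 | (1R)-3-methylcyclohex-2-en-1-yl propanoate | CCC(=O)O[C@H]1C=C(C)CCC1 | intermediate
5 | (Z)-tert-butyldimethylsilyl ketene acetal of 4 | C/C=C(\O[Si](C)(C)C(C)(C)C)O[C@H]1C=C(C)CCC1 | intermediate (not isolated)
6 | tert-butyldimethylsilyl (2R)-2-[(1S)-1-methylcyclohex-2-en-1-yl]propanoate | C[C@@H](C(=O)O[Si](C)(C)C(C)(C)C)[C@]1(C)C=CCCC1 | intermediate (not isolated)
7 | methyl (2R)-2-[(1S)-1-methylcyclohex-2-en-1-yl]propanoate | C[C@@H](C(=O)OC)[C@]1(C)C=CCCC1 | intermediate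
8 | methyl (2R)-2-[(1S)-3-hydroxy-1-methylcyclohexyl]propanoate (carbinol epimers) | C[C@@H](C(=O)OC)[C@]1(C)CC(O)CCC1 | intermediate
9 | methyl (2R)-2-[(1S)-1-methyl-3-oxocyclohexyl]propanoate | C[C@@H](C(=O)OC)[C@]1(C)CC(=O)CCC1 | intermediate (not isolated)
10 | methyl (2R)-2-[(1S)-1-methyl-5-oxocyclohex-3-en-1-yl]propanoate | C[C@@H](C(=O)OC)[C@]1(C)CC(=O)C=CC1 | intermediate
11 | methyl (2R)-2-[(1S)-5-{[tert-butyl(dimethyl)silyl]oxy}-1-methylcyclohexa-3,5-dien-1-yl]propanoate | C[C@@H](C(=O)OC)[C@]1(C)C=C(O[Si](C)(C)C(C)(C)C)C=CC1 | intermediate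
12 | (2R)-2-[(1S)-5-{[tert-butyl(dimethyl)silyl]oxy}-1-methylcyclohexa-3,5-dien-1-yl]propanal | C[C@@H](C=O)[C@]1(C)C=C(O[Si](C)(C)C(C)(C)C)C=CC1 | intermediate
13 | phenyl vinyl sulfone | C=CS(=O)(=O)c1ccccc1 | starting material
14 | 1-(phenylsulfonyl)vinyllithium | [Li]C(=C)S(=O)(=O)c1ccccc1 | intermediate (not isolated)
15 | lithium alkoxide from Felkin–Anh addition of 14 to 12 (C3 carbinol as in the target; silyl dienol ether intact) | C[C@@H]([C@H]([O-])C(=C)S(=O)(=O)c1ccccc1)[C@]2(C)C=C(O[Si](C)(C)C(C)(C)C)C=CC2.[Li+] | intermediate (not isolated)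
16 | ring-closed 3α-hydroxy-2-(phenylsulfonyl) enone, epimers at the ring-fusion carbon C10 and at C2 | O=C1C=CC[C@]2(C)[C@@H](C)[C@H](O)C(S(=O)(=O)c3ccccc3)CC12 | intermediate (not isolated)
17 | (4aR,5R,6S,8aR)-6-hydroxy-4a,5-dimethyl-7-(phenylsulfonyl)-4a,5,6,7,8,8a-hexahydronaphthalen-1(4H)-one (trans-fused; C7 epimers) | O=C1C=CC[C@]2(C)[C@@H](C)[C@H](O)C(S(=O)(=O)c3ccccc3)C[C@@H]12 | intermediate
18 | isopropenylmagnesium bromide | CC(=C)[Mg]Br | starting material
19 | 7α-isopropenyl Δ8 trimethylsilyl enol ether with 3α-OSiMe3 and 2-sulfonyl groups | C=C(C)[C@@H]1C[C@]2(C)[C@@H](C)[C@H](O[Si](C)(C)C)C(S(=O)(=O)c3ccccc3)C[C@H]2C(O[Si](C)(C)C)=C1 | intermediate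
20 | 8α,9α-epoxide of 19 (9-trimethylsilyloxy oxirane) | C=C(C)[C@@H]1C[C@]2(C)[C@@H](C)[C@H](O[Si](C)(C)C)C(S(=O)(=O)c3ccccc3)C[C@H]2[C@]4(O[Si](C)(C)C)O[C@H]14 | intermediate (not isolated)
21 | 3α,8α-bis(trimethylsilyloxy)-9-ketone | C=C(C)[C@@H]1C[C@]2(C)[C@@H](C)[C@H](O[Si](C)(C)C)C(S(=O)(=O)c3ccccc3)C[C@H]2C(=O)[C@@H]1O[Si](C)(C)C | intermediate (not isolated)
22 | 3α,8α-dihydroxy-7α-isopropenyl-2-(phenylsulfonyl)-9-ketone (trans-fused) | C=C(C)[C@@H]1C[C@]2(C)[C@@H](C)[C@H](O)C(S(=O)(=O)c3ccccc3)C[C@H]2C(=O)[C@@H]1O | intermediate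
23 | dilithium 3,8-dialkoxide of 22 | C=C(C)[C@@H]1C[C@]2(C)[C@@H](C)[C@H]([O-])C(S(=O)(=O)c3ccccc3)C[C@H]2C(=O)[C@@H]1[O-].[Li+].[Li+] | intermediate (not isolated)
24 | (1S,2R,3S,4aR,5R,6R,8aR)-4a,5-dimethyl-3-(prop-1-en-2-yl)decahydronaphthalene-1,2,6-triol | C=C(C)[C@@H]1C[C@]2(C)[C@@H](C)[C@H](O)CC[C@H]2[C@H](O)[C@@H]1O | intermediate
25 | 8,9-O-isopropylidene derivative of 24 (C3 hydroxyl free) | C=C(C)[C@@H]1C[C@]2(C)[C@@H](C)[C@H](O)CC[C@H]2[C@@H]3OC(C)(C)O[C@H]13 | intermediate
26 | [bis(2,2,2-trifluoroethoxy)phosphoryl]acetic acid | OC(=O)CP(=O)(OCC(F)(F)F)OCC(F)(F)F | starting material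
27 | C3 [bis(2,2,2-trifluoroethoxy)phosphoryl]acetate of 25 | C=C(C)[C@@H]1C[C@]2(C)[C@@H](C)[C@H](OC(=O)CP(=O)(OCC(F)(F)F)OCC(F)(F)F)CC[C@H]2[C@@H]3OC(C)(C)O[C@H]13 | intermediate
28 | methyl (2R)-2-hydroxybutanoate | CC[C@@H](O)C(=O)OC | starting material
29 | angelic acid, (2Z)-2-methylbut-2-enoic acid | C/C=C(/C)C(=O)O | starting material
30 | angelic 2,4,6-trichlorobenzoic anhydride | C/C=C(/C)C(=O)OC(=O)c1c(Cl)cc(Cl)cc1Cl | intermediate (not isolated)
31 | methyl (2R)-2-{[(2Z)-2-methylbut-2-enoyl]oxy}butanoate | CC[C@@H](OC(=O)/C(C)=C\C)C(=O)OC | intermediate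
32 | (2R)-1-oxobutan-2-yl (2Z)-2-methylbut-2-enoate | CC[C@@H](OC(=O)/C(C)=C\C)C=O | intermediate
33 | potassium salt of the phosphonate carbanion of 27 | C=C(C)[C@@H]1C[C@]2(C)[C@@H](C)[C@H](OC(=O)[CH-]P(=O)(OCC(F)(F)F)OCC(F)(F)F)CC[C@H]2[C@@H]3OC(C)(C)O[C@H]13.[K+] | intermediate (not isolated)
34 | 8,9-O-isopropylidene derivative of the target | C=C(C)[C@@H]1C[C@]2(C)[C@@H](C)[C@H](OC(=O)/C=C\[C@@H](CC)OC(=O)/C(C)=C\C)CC[C@H]2[C@@H]3OC(C)(C)O[C@H]13 | intermediate
35 | (1R,2R,4aR,5S,6R,7S,8aR)-5,6-dihydroxy-1,8a-dimethyl-7-(prop-1-en-2-yl)decahydronaphthalen-2-yl (2Z,4R)-4-{[(2Z)-2-methylbut-2-enoyl]oxy}hex-2-enoate | C=C(C)[C@@H]1C[C@]2(C)[C@@H](C)[C@H](OC(=O)/C=C\[C@@H](CC)OC(=O)/C(C)=C\C)CC[C@H]2[C@H](O)[C@@H]1O | target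

**Step count and risks**

Total steps: 17. Longest linear sequence: 15 (steps 1–13, 16, 17); steps 14 and 15 make the aldehyde fragment.

Step 8. What may go wrong: the fluoride-generated dienolate is protonated or adds to a second molecule before the endo ring closure, the sulfonyl carbanion adds on to C7 of the enone to give a bridged by-product, Felkin control is incomplete, or the ring fusion does not equilibrate fully. The fallback sets out from 12 and returns at 24, making the two ring-A bonds in separate steps. Felkin–Anh addition of CH2=CHMgBr to 12 gives the allylic alcohol F1. 9-BBN followed by H2O2/NaOH hydroborates only the terminal vinyl group to give the 1,3-diol F2. I2, PPh3 and imidazole convert the primary hydroxyl into the iodide F3. Bu4NF frees the dienolate, which closes ring A by 6-exo-tet α′-alkylation, and DBU equilibration gives the sulfone-free trans-fused hydroxy enone F4. The conditions of step 9 give the bis-silyl compound F5, those of step 10 the dihydroxy ketone F6, and those of step 11 (now only a ketone reduction) give 24.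

Step 11. What may go wrong: reductive loss of the C8 oxygen next to the ketyl, or incomplete equilibration to the equatorial C9 alcohol. The fallback sets out from 17 and returns at 25, replacing the ketone reduction by a face-selective dihydroxylation while the isopropenyl group is masked as an acetyl group. With the C3 hydroxyl silylated in situ (Me3SiCl, Et3N), conjugate addition of lithium bis(1-ethoxyvinyl)cuprate (from ethyl vinyl ether, tBuLi and CuI), trapping of the enolate with PhNTf2 and mild aqueous oxalic acid give the 7α-acetyl enol triflate F7. Pd(OAc)2/PPh3 with HCO2H–Bu3N reduces the triflate to the Δ8 alkene F8. OsO4 (cat.) with N-methylmorpholine N-oxide should add from the α face, anti to the C5 methyl, to give the cis-diol F9. 2,2-Dimethoxypropane/PPTS gives the acetonide F10. The Tebbe reagent Cp2Ti(μ-Cl)(μ-CH2)AlMe2 methylenates the acetyl group to give the isopropenyl sulfone F11. Sodium amalgam Na(Hg) with Na2HPO4 in MeOH removes the sulfone to give 25.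

Step 3. What may go wrong: leakage through the chair-like transition state or imperfect ketene acetal geometry, which erodes the C4 configuration (C5 is secure). The fallback sets out from 2 and returns at 7, setting C5 and C4 in separate steps. Johnson–Claisen rearrangement of 2 with MeC(OEt)3 and catalytic EtCO2H at 140 °C gives the ethyl ester F12. LiOH gives the acid F13. Pivaloyl chloride/Et3N and then the lithium salt of (4R)-4-benzyl-1,3-oxazolidin-2-one give the imide F14. Evans alkylation (NaN(SiMe3)2, MeI, −78 °C) installs the C4 methyl under auxiliary control to give the methylated imide F15. MeOMgBr in MeOH cleaves the auxiliary to give 7.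

Further compounds
F1 | step 8 | allylic alcohol from vinyl addition to 12 (silyl dienol ether intact) | C[C@@H]([C@H](O)C=C)[C@]1(C)C=C(O[Si](C)(C)C(C)(C)C)C=CC1
F2 | step 8 | 1,3-diol from hydroboration of F1 | C[C@@H]([C@H](O)CCO)[C@]1(C)C=C(O[Si](C)(C)C(C)(C)C)C=CC1
F3 | step 8 | primary iodide from F2 | C[C@@H]([C@H](O)CCI)[C@]1(C)C=C(O[Si](C)(C)C(C)(C)C)C=CC1
F4 | step 8 | sulfone-free trans-fused 3α-hydroxy enone | O=C1C=CC[C@]2(C)[C@@H](C)[C@H](O)CC[C@@H]12
F5 | step 8 | sulfone-free bis(trimethylsilyl) compound (analogue of 19) | C=C(C)[C@@H]1C[C@]2(C)[C@@H](C)[C@H](O[Si](C)(C)C)CC[C@H]2C(O[Si](C)(C)C)=C1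
F6 | step 8 | sulfone-free 3α,8α-dihydroxy-9-ketone (analogue of 22) | C=C(C)[C@@H]1C[C@]2(C)[C@@H](C)[C@H](O)CC[C@H]2C(=O)[C@@H]1O
F7 | step 11 | 7α-acetyl Δ8 enol triflate (3α-hydroxy, 2-sulfonyl) | CC(=O)[C@@H]1C[C@]2(C)[C@@H](C)[C@H](O)C(S(=O)(=O)c3ccccc3)C[C@H]2C(OS(=O)(=O)C(F)(F)F)=C1
F8 | step 11 | 7α-acetyl Δ8 alkene | CC(=O)[C@@H]1C[C@]2(C)[C@@H](C)[C@H](O)C(S(=O)(=O)c3ccccc3)C[C@H]2C=C1
F9 | step 11 | 7α-acetyl 3α,8α,9α-triol | CC(=O)[C@@H]1C[C@]2(C)[C@@H](C)[C@H](O)C(S(=O)(=O)c3ccccc3)C[C@H]2[C@H](O)[C@@H]1O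
F10 | step 11 | 8,9-acetonide of F9 | CC(=O)[C@@H]1C[C@]2(C)[C@@H](C)[C@H](O)C(S(=O)(=O)c3ccccc3)C[C@H]2[C@@H]4OC(C)(C)O[C@H]14
F11 | step 11 | 2-(phenylsulfonyl) derivative of 25 | C=C(C)[C@@H]1C[C@]2(C)[C@@H](C)[C@H](O)C(S(=O)(=O)c3ccccc3)C[C@H]2[C@@H]4OC(C)(C)O[C@H]14
F12 | step 3 | ethyl 2-[(1R)-1-methylcyclohex-2-en-1-yl]acetate | CCOC(=O)C[C@]1(C)C=CCCC1
F13 | step 3 | 2-[(1R)-1-methylcyclohex-2-en-1-yl]acetic acid | OC(=O)C[C@]1(C)C=CCCC1
F14 | step 3 | (4R)-4-benzyl-3-{2-[(1R)-1-methylcyclohex-2-en-1-yl]acetyl}-1,3-oxazolidin-2-one | O=C(C[C@]1(C)C=CCCC1)N1[C@H](Cc2ccccc2)COC1=O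
F15 | step 3 | (4R)-4-benzyl-3-{(2R)-2-[(1S)-1-methylcyclohex-2-en-1-yl]propanoyl}-1,3-oxazolidin-2-one | O=C([C@H](C)[C@]1(C)C=CCCC1)N1[C@H](Cc2ccccc2)COC1=O
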